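The carbocycle (ring A: C1 quaternary, C2=O, C3 with the acid side chain, C4–OH, C5 and C6 shared with dihydropyranone ring B, whose oxygen sits on C6 and whose ketone C4' sits on C5) is a cyclic vinylogous acid. Hence C4–C5 and C2–C3 are Claisen bonds, and C6 is the β-carbon of C4'=O. Both rings are unzipped to an ynone ester in which the cyclobutane (ring C) is the only ring. In one pot PMe3 shifts the ester acyl group from oxygen to C5, the freed alkoxide closes ring B at C6, and LiN(SiMe3)2 closes ring A last by Dieckmann condensation. C1 is set beforehand by double Fráter–Seebach alkylation.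

Key step: step 16

Assumption: the target and its methyl ester are written as the C4–OH/C2=O enol tautomer, and the enol tautomers interconvert freely.
Labels: C1–C6 (ring A) and C2', C3', C4' (ring B: O–C2'H(Me)–C3'H(Me)–C4'=O) are the labels defined above, not the locants of the systematic names.

Step 1
Reactants: 1 (1S,5S)-(−)-verbenone
Product: 2 (1S,3R)-3-acetyl-2,2-dimethylcyclobutane-1-carboxylic acid [(−)-cis-pinononic acid]
Conditions: RuCl3·xH2O (2 mol %), NaIO4, MeCN/EtOAc/H2O, rt
Reagents that add atoms: sodium periodate, [Na+].[O-]I(=O)(=O)=O; water, O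
Why: Oxidative cleavage of the enone C=C bond by RuO4 made in situ, with loss of the former =CH carbon as CO2 from the α-keto acid first formed, cuts the six-membered ring of the cheap pinane skeleton and keeps its two bridgehead stereocentres as the cis-1,3 pair of ring C.

Step 2
Reactants: 2 (1S,3R)-3-acetyl-2,2-dimethylcyclobutane-1-carboxylic acid
Product: 3 (1S,3S)-2,2-dimethyl-3-(prop-1-en-2-yl)cyclobutane-1-carboxylic acid
Conditions: Ph3PCH3Br, KOtBu, THF, 0 °C to rt; then 1 M HCl
Reagents that add atoms: methyltriphenylphosphonium bromide, C[P+](c1ccccc1)(c1ccccc1)c1ccccc1.[Br-]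
Why: Wittig methylenation of the methyl ketone on the potassium carboxylate, in which the non-stabilised ylide should add faster than it enolises the ketone so that the cis relationship is kept.

Step 3
Reactants: 3 (1S,3S)-2,2-dimethyl-3-(prop-1-en-2-yl)cyclobutane-1-carboxylic acid
Product: 4 [(1S,3S)-2,2-dimethyl-3-(prop-1-en-2-yl)cyclobutyl]methanol
Conditions: LiAlH4, Et2O, 0 °C to rt
Reagents that add atoms: none
Why: Hydride reduction of the acid to the primary alcohol leaves the isolated alkene and both stereocentres untouched.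

Step 4
Reactants: 4 [(1S,3S)-2,2-dimethyl-3-(prop-1-en-2-yl)cyclobutyl]methanol
Product: 5 (1S,3S)-1-(iodomethyl)-2,2-dimethyl-3-(prop-1-en-2-yl)cyclobutane
Conditions: PPh3, imidazole, I2, CH2Cl2, 0 °C to rt
Reagents that add atoms: iodine, II
Why: Appel-type iodination runs by SN2 displacement of the oxyphosphonium group at the primary carbon, so no cyclobutylcarbinyl cation and no ring expansion should arise.

Step 5
Reactants: 6 methyl (S)-3-hydroxybutanoate (in excess); 5 (1S,3S)-1-(iodomethyl)-2,2-dimethyl-3-(prop-1-en-2-yl)cyclobutane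
Product: 7 methyl (2S,3S)-2-{[(1R,3S)-2,2-dimethyl-3-(prop-1-en-2-yl)cyclobutyl]methyl}-3-hydroxybutanoate
Conditions: LiN(iPr)2 (2.1 equiv per 6), THF, −78 to −20 °C; 5, DMPU, −20 to 0 °C
Reagents that add atoms: none
Why: Fráter–Seebach alkylation, in which the lithium-chelated alkoxide enolate is attacked anti to the carbinol methyl group to give the 2,3-anti ester, with DMPU raising the rate for the β-branched iodide.

Step 6
Reactants: 7 methyl (2S,3S)-2-{[(1R,3S)-2,2-dimethyl-3-(prop-1-en-2-yl)cyclobutyl]methyl}-3-hydroxybutanoate; 8 1-bromo-3-methylbut-2-ene (prenyl bromide)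
Product: 9 methyl (2R)-2-{[(1R,3S)-2,2-dimethyl-3-(prop-1-en-2-yl)cyclobutyl]methyl}-2-[(1S)-1-hydroxyethyl]-5-methylhex-4-enoate
Conditions: LiN(iPr)2 (2.5 equiv), THF, −78 to 0 °C; 8, −78 to −20 °C
Reagents that add atoms: none
Why: Second Fráter–Seebach alkylation, in which chelation fixes the geometry of the tetrasubstituted enolate whatever the α-configuration of 7 was and prenyl bromide again enters anti to the carbinol methyl group, which sets C1 as (R).

Step 7
Reactants: 9 methyl (2R)-2-{[(1R,3S)-2,2-dimethyl-3-(prop-1-en-2-yl)cyclobutyl]methyl}-2-[(1S)-1-hydroxyethyl]-5-methylhex-4-enoate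
Product: 10 methyl (2R)-2-acetyl-2-{[(1R,3S)-2,2-dimethyl-3-(prop-1-en-2-yl)cyclobutyl]methyl}-5-methylhex-4-enoate
Conditions: Dess–Martin periodinane (DMP), CH2Cl2, 0 °C to rt
Reagents that add atoms: none
Why: Dess–Martin oxidation removes the now spent carbinol stereocentre under near-neutral conditions, and the quaternary C1 cannot epimerise.

Step 8
Reactants: 10 methyl (2R)-2-acetyl-2-{[(1R,3S)-2,2-dimethyl-3-(prop-1-en-2-yl)cyclobutyl]methyl}-5-methylhex-4-enoate
Product: 12 methyl (2R)-2-{[(1R,3S)-2,2-dimethyl-3-(prop-1-en-2-yl)cyclobutyl]methyl}-2-ethynyl-5-methylhex-4-enoate, via enol phosphate 11 (not isolated)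
Conditions: LiN(iPr)2, THF, −78 °C; ClP(O)(OEt)2, −78 °C to rt; then LiN(iPr)2 (2.3 equiv), −78 °C to rt
Reagents that add atoms: diethyl chlorophosphate, CCOP(=O)(Cl)OCC (its atoms are held only by 11)
Why: Enol phosphate formation at the only enolisable (methyl) side followed by base-induced elimination is the standard methyl ketone to terminal alkyne conversion, and neither the ester, which has no α-hydrogen, nor C1 can be touched.

Step 9
Reactants: 13 methyl (R)-3-hydroxybutanoate
Product: 14 methyl (2R,3R)-3-hydroxy-2-methylbutanoate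
Conditions: LiN(iPr)2 (2.1 equiv), THF, −78 to −20 °C; MeI, −78 to 0 °C
Reagents that add atoms: iodomethane, CI
Why: Fráter–Seebach methylation anti to the carbinol methyl group of the chelated dianion sets the (2R,3R) anti pair that becomes the trans-dimethyl unit C3'/C2' of ring B.

Step 10
Reactants: 14 methyl (2R,3R)-3-hydroxy-2-methylbutanoate
Product: 15 (2R,3R)-3-hydroxy-N-methoxy-N,2-dimethylbutanamide
Conditions: MeNH(OMe)·HCl, iPrMgCl, THF, −20 to 0 °C
Reagents that add atoms: N,O-dimethylhydroxylamine hydrochloride, CNOC.Cl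
Why: Weinreb amide formation by magnesium amide aminolysis of the ester, with the hydroxyl group masked as its magnesium alkoxide and no enolisation of the α-centre at this temperature.

Step 11
Reactants: 12 methyl (2R)-2-{[(1R,3S)-2,2-dimethyl-3-(prop-1-en-2-yl)cyclobutyl]methyl}-2-ethynyl-5-methylhex-4-enoate; 15 (2R,3R)-3-hydroxy-N-methoxy-N,2-dimethylbutanamide
Product: 16 methyl (2R,6R,7R)-2-{[(1R,3S)-2,2-dimethyl-3-(prop-1-en-2-yl)cyclobutyl]methyl}-7-hydroxy-6-methyl-2-(3-methylbut-2-en-1-yl)-5-oxooct-3-ynoate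
Conditions: 12, LiN(iPr)2, THF, −78 °C; 15 pretreated with iPrMgCl (1 equiv), THF, −20 °C; combine, −78 to 0 °C
Reagents that add atoms: none
Why: Acylation of a lithium acetylide by a Weinreb amide stops at the chelated tetrahedral adduct so that the ynone is freed only on work-up, and the preformed magnesium alkoxide saves a protecting group and an equivalent of acetylide.

Step 12
Reactants: 17 (E)-oct-2-enal; 18 dimethyl malonate
Product: 19 dimethyl 2-[(3R)-1-oxooctan-3-yl]propanedioate
Conditions: (S)-2-[diphenyl(trimethylsilyloxy)methyl]pyrrolidine (10 mol %), PhCO2H (10 mol %), EtOH, 0 °C to rt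
Reagents that add atoms: none
Why: Iminium-catalysed Michael addition, in which the diphenyl(silyloxy)methyl group of the E,s-trans iminium ion shields one face of the enal β-carbon so that malonate should add to the other face and give the (R) adduct.

Step 13
Reactants: 19 dimethyl 2-[(3R)-1-oxooctan-3-yl]propanedioate
Product: 20 (3R)-3-(1,3-dimethoxy-1,3-dioxopropan-2-yl)octanoic acid
Conditions: NaClO2, NaH2PO4, 2-methyl-2-butene, tBuOH/H2O, rt
Reagents that add atoms: sodium chlorite, [Na+].[O-]Cl=O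
Why: Pinnick oxidation converts the aldehyde into the acid without touching the β-stereocentre or the malonate.

Step 14
Reactants: 20 (3R)-3-(1,3-dimethoxy-1,3-dioxopropan-2-yl)octanoic acid
Product: 21 (3R)-3-(2-methoxy-2-oxoethyl)octanoic acid
Conditions: LiCl, H2O, DMSO, 140 °C
Reagents that add atoms: none
Why: Krapcho dealkoxycarbonylation removes one of the geminal esters only, which leaves the two arms of the 3-pentylglutarate differentiated as acid and methyl ester around a centre that is α to no carbonyl group.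

Step 15
Reactants: 16 methyl (2R,6R,7R)-2-{[(1R,3S)-2,2-dimethyl-3-(prop-1-en-2-yl)cyclobutyl]methyl}-7-hydroxy-6-methyl-2-(3-methylbut-2-en-1-yl)-5-oxooct-3-ynoate; 21 (3R)-3-(2-methoxy-2-oxoethyl)octanoic acid
Product: 22 methyl (2R,6R,7R)-2-{[(1R,3S)-2,2-dimethyl-3-(prop-1-en-2-yl)cyclobutyl]methyl}-7-{[(3S)-3-(2-methoxy-2-oxoethyl)octanoyl]oxy}-6-methyl-2-(3-methylbut-2-en-1-yl)-5-oxooct-3-ynoate
Conditions: EDC·HCl, DMAP (10 mol %), CH2Cl2, 0 °C
Reagents that add atoms: none
Why: Steglich esterification of the secondary alcohol by carbodiimide activation at low temperature is mild enough to avoid β-elimination of the new acyloxy group.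

Step 16
Reactants: 22 methyl (2R,6R,7R)-2-{[(1R,3S)-2,2-dimethyl-3-(prop-1-en-2-yl)cyclobutyl]methyl}-7-{[(3S)-3-(2-methoxy-2-oxoethyl)octanoyl]oxy}-6-methyl-2-(3-methylbut-2-en-1-yl)-5-oxooct-3-ynoate
Product: 24 methyl (3S)-3-[(2R,3R,8R)-8-{[(1R,3S)-2,2-dimethyl-3-(prop-1-en-2-yl)cyclobutyl]methyl}-5-hydroxy-2,3-dimethyl-8-(3-methylbut-2-en-1-yl)-4,7-dioxo-3,4,7,8-tetrahydro-2H-chromen-6-yl]octanoate, via 5-acylpyranone 23 (not isolated)
Conditions: PMe3 (20 mol %), THF, 0 °C to rt; then LiN(SiMe3)2 (1.5 equiv), −78 to 0 °C; then 1 M HCl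
Reagents that add atoms: none
Why: Proposed new method: PMe3 adds to C6 of the ynone, the C5 carbanion so formed takes the acyl carbon C4 from the neighbouring C2' ester through a six-membered transition state (C4–C5 bond), the freed C2' alkoxide displaces the phosphine at C6 to give 23, and LiN(SiMe3)2 then deprotonates C3 so that the enolate attacks the C2 methyl ester (C2–C3 bond) and methoxide leaves. The closest known reaction types are the phosphine-catalysed tandem acyl transfer–cyclisation of 2-(acyloxy)aryl ynones to 3-acylchromones, extended here from aryl esters to an alkyl ester, and the Dieckmann condensation. Ring B closes first by 6-endo-trig addition–elimination at C6, ring A closes last by 6-(enolendo)-exo-trig acylation. No new stereocentre is formed: C1, C2', C3', the side-chain centre and ring C are carried in from 22 and C3 ends sp2-hybridised. The step needs the ring oxygen on the hindered C6 and not on C4, which a triketone cyclodehydration would not deliver; here C6 is the only electrophilic alkyne carbon, and since C1 bears no hydrogen the ynone cannot isomerise to a dienone under phosphine catalysis. It also needs deprotonation at the C3 methylene rather than at the tertiary C3'–H, which kinetic base at low temperature favours, and the delocalised enolate of 24 is the thermodynamic sink that then protects ring B from β-elimination.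

Step 17
Reactants: 24 methyl (3S)-3-[(2R,3R,8R)-8-{[(1R,3S)-2,2-dimethyl-3-(prop-1-en-2-yl)cyclobutyl]methyl}-5-hydroxy-2,3-dimethyl-8-(3-methylbut-2-en-1-yl)-4,7-dioxo-3,4,7,8-tetrahydro-2H-chromen-6-yl]octanoate
Product: 25 (3S)-3-[(2R,3R,8R)-8-{[(1R,3S)-2,2-dimethyl-3-(prop-1-en-2-yl)cyclobutyl]methyl}-5-hydroxy-2,3-dimethyl-8-(3-methylbut-2-en-1-yl)-4,7-dioxo-3,4,7,8-tetrahydro-2H-chromen-6-yl]octanoic acid (CNP0208815.1)
Conditions: LiOH, THF/MeOH/H2O, rt; then 1 M HCl to pH 3
Reagents that add atoms: lithium hydroxide, [Li+].[OH-]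
Why: Saponification of the only remaining ester, during which the ring A vinylogous acid is present as its delocalised anion and so shields ring B from hydroxide attack and from enolisation at C3'.

Compound list
1 | (1S,5S)-(−)-verbenone | CC1=CC(=O)[C@H]2C[C@@H]1C2(C)C | starting material
2 | (1S,3R)-3-acetyl-2,2-dimethylcyclobutane-1-carboxylic acid | OC(=O)[C@H]1C[C@@H](C(C)=O)C1(C)C | intermediate
3 | (1S,3S)-2,2-dimethyl-3-(prop-1-en-2-yl)cyclobutane-1-carboxylic acid | OC(=O)[C@H]1C[C@@H](C(C)=C)C1(C)C | intermediate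
4 | [(1S,3S)-2,2-dimethyl-3-(prop-1-en-2-yl)cyclobutyl]methanol | OC[C@H]1C[C@@H](C(C)=C)C1(C)C | intermediate
5 | (1S,3S)-1-(iodomethyl)-2,2-dimethyl-3-(prop-1-en-2-yl)cyclobutane | IC[C@H]1C[C@@H](C(C)=C)C1(C)C | intermediate
6 | methyl (S)-3-hydroxybutanoate | C[C@H](O)CC(=O)OC | starting material
7 | methyl (2S,3S)-2-{[(1R,3S)-2,2-dimethyl-3-(prop-1-en-2-yl)cyclobutyl]methyl}-3-hydroxybutanoate | O[C@@H](C)[C@H](C[C@H]1C[C@@H](C(C)=C)C1(C)C)C(=O)OC | intermediate
8 | 1-bromo-3-methylbut-2-ene | CC(C)=CCBr | starting material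
9 | methyl (2R)-2-{[(1R,3S)-2,2-dimethyl-3-(prop-1-en-2-yl)cyclobutyl]methyl}-2-[(1S)-1-hydroxyethyl]-5-methylhex-4-enoate | O[C@@H](C)[C@](C[C@H]1C[C@@H](C(C)=C)C1(C)C)(CC=C(C)C)C(=O)OC | intermediate
10 | methyl (2R)-2-acetyl-2-{[(1R,3S)-2,2-dimethyl-3-(prop-1-en-2-yl)cyclobutyl]methyl}-5-methylhex-4-enoate | CC(=O)[C@](C[C@H]1C[C@@H](C(C)=C)C1(C)C)(CC=C(C)C)C(=O)OC | intermediate
11 | methyl (2R)-2-[1-(diethoxyphosphoryloxy)ethenyl]-2-{[(1R,3S)-2,2-dimethyl-3-(prop-1-en-2-yl)cyclobutyl]methyl}-5-methylhex-4-enoate | C=C(OP(=O)(OCC)OCC)[C@](C[C@H]1C[C@@H](C(C)=C)C1(C)C)(CC=C(C)C)C(=O)OC | intermediate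
12 | methyl (2R)-2-{[(1R,3S)-2,2-dimethyl-3-(prop-1-en-2-yl)cyclobutyl]methyl}-2-ethynyl-5-methylhex-4-enoate | C#C[C@](C[C@H]1C[C@@H](C(C)=C)C1(C)C)(CC=C(C)C)C(=O)OC | intermediate
13 | methyl (R)-3-hydroxybutanoate | C[C@@H](O)CC(=O)OC | starting material
14 | methyl (2R,3R)-3-hydroxy-2-methylbutanoate | O[C@H](C)[C@@H](C)C(=O)OC | intermediate
15 | (2R,3R)-3-hydroxy-N-methoxy-N,2-dimethylbutanamide | O[C@H](C)[C@@H](C)C(=O)N(C)OC | intermediate
16 | methyl (2R,6R,7R)-2-{[(1R,3S)-2,2-dimethyl-3-(prop-1-en-2-yl)cyclobutyl]methyl}-7-hydroxy-6-methyl-2-(3-methylbut-2-en-1-yl)-5-oxooct-3-ynoate | O[C@H](C)[C@@H](C)C(=O)C#C[C@](C[C@H]1C[C@@H](C(C)=C)C1(C)C)(CC=C(C)C)C(=O)OC | intermediate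
17 | (E)-oct-2-enal | CCCCC/C=C/C=O | starting material
18 | dimethyl malonate | COC(=O)CC(=O)OC | starting material
19 | dimethyl 2-[(3R)-1-oxooctan-3-yl]propanedioate | O=CC[C@@H](CCCCC)C(C(=O)OC)C(=O)OC | intermediate
20 | (3R)-3-(1,3-dimethoxy-1,3-dioxopropan-2-yl)octanoic acid | OC(=O)C[C@@H](CCCCC)C(C(=O)OC)C(=O)OC | intermediate
21 | (3R)-3-(2-methoxy-2-oxoethyl)octanoic acid | OC(=O)C[C@@H](CCCCC)CC(=O)OC | intermediate
22 | methyl (2R,6R,7R)-2-{[(1R,3S)-2,2-dimethyl-3-(prop-1-en-2-yl)cyclobutyl]methyl}-7-{[(3S)-3-(2-methoxy-2-oxoethyl)octanoyl]oxy}-6-methyl-2-(3-methylbut-2-en-1-yl)-5-oxooct-3-ynoate | COC(=O)C[C@H](CCCCC)CC(=O)O[C@H](C)[C@@H](C)C(=O)C#C[C@](C[C@H]1C[C@@H](C(C)=C)C1(C)C)(CC=C(C)C)C(=O)OC | intermediate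
23 | methyl (2R)-2-{[(1R,3S)-2,2-dimethyl-3-(prop-1-en-2-yl)cyclobutyl]methyl}-2-{(2R,3R)-5-[(3R)-3-(2-methoxy-2-oxoethyl)octanoyl]-2,3-dimethyl-4-oxo-3,4-dihydro-2H-pyran-6-yl}-5-methylhex-4-enoate | COC(=O)C[C@H](CCCCC)CC(=O)C1=C(O[C@H](C)[C@@H](C)C1=O)[C@](C[C@H]2C[C@@H](C(C)=C)C2(C)C)(CC=C(C)C)C(=O)OC | intermediate
24 | methyl (3S)-3-[(2R,3R,8R)-8-{[(1R,3S)-2,2-dimethyl-3-(prop-1-en-2-yl)cyclobutyl]methyl}-5-hydroxy-2,3-dimethyl-8-(3-methylbut-2-en-1-yl)-4,7-dioxo-3,4,7,8-tetrahydro-2H-chromen-6-yl]octanoate | C=C(C)[C@@H]1C[C@H](C[C@@]2(CC=C(C)C)C(=O)C([C@@H](CCCCC)CC(=O)OC)=C(O)C3=C2O[C@H](C)[C@@H](C)C3=O)C1(C)C | intermediate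
25 | (3S)-3-[(2R,3R,8R)-8-{[(1R,3S)-2,2-dimethyl-3-(prop-1-en-2-yl)cyclobutyl]methyl}-5-hydroxy-2,3-dimethyl-8-(3-methylbut-2-en-1-yl)-4,7-dioxo-3,4,7,8-tetrahydro-2H-chromen-6-yl]octanoic acid | C=C(C)[C@@H]1C[C@H](C[C@@]2(CC=C(C)C)C(=O)C([C@@H](CCCCC)CC(=O)O)=C(O)C3=C2O[C@H](C)[C@@H](C)C3=O)C1(C)C | target

Total step count: 17. Longest linear sequence: 12 steps (steps 1–8, 11, 15, 16, 17).

Steps most likely to fail

Step 16 (bears the label).
- **What may go wrong:** Addition of the phosphine to C6 next to the quaternary C1 may be too slow. Proton transfer to the C5 carbanion may outrun acyl transfer and start β-elimination of the acyloxy group. In the second stage, enolisation at C3' may open ring B by a retro-oxa-Michael process and erode C2'/C3'.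
- **Fallback (known chemistry only):** It sets out from 16 and 21 and comes back at 23. Compound 16 is silylated (Et3SiCl, imidazole) to the triethylsilyl ether F1. Pyrrolidine adds to the ynone to give the (E)-enaminone F2 with nitrogen on C6. Compound 21 is turned with oxalyl chloride into the acid chloride F3, which C-acylates the enaminone at C5 (pyridine, CH2Cl2) to the diacyl enamine F4. Aqueous HF in MeCN removes the silyl group, and the hydroxyl group displaces pyrrolidine at C6 to give 23. This is now isolated and cyclised with LiN(SiMe3)2 as in the second stage of step 16.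

Step 5.
- **What may go wrong:** SN2 displacement at the β-branched iodide may be slower than decay of the dianion by retro-aldol cleavage and self-condensation.
- **Fallback:** It sets out from 5 and comes back at 9. The sodium enolate of commercial methyl acetoacetate (NaH, DMF, 60 °C), a far more robust nucleophile, is alkylated with 5 to the keto ester F5 (both α-epimers). An (S)-selective ketoreductase (NADPH, iPrOH) reduces the ketone to the (3S)-hydroxy ester F6 (both α-epimers). Step 6 erases the α-centre, so the mixture is carried through the conditions of step 6 and meets the route at 9.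

Step 6.
- **What may go wrong:** Deprotonation of the hindered α-C–H may be incomplete, or partial loss of chelation may lower the facial bias and erode C1.
- **Fallback:** It sets out from 7 and comes back at 10. Compound 7 is oxidised with DMP to the keto ester F5. Condensation with L-valine tert-butyl ester gives the Z-enamine F7. LiN(iPr)2 in toluene with one donor ligand, then 8, gives the alkylated imine F8. In the tridentate lithium chelate the isopropyl group has shielded one face, and the choice of donor ligand on lithium (THF or HMPA) decides which face stays open, so the (R) centre is within reach. Dilute aqueous citric acid then frees 10.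

Further compounds
F1 | step 16 | methyl (2R,6R,7R)-2-{[(1R,3S)-2,2-dimethyl-3-(prop-1-en-2-yl)cyclobutyl]methyl}-6-methyl-2-(3-methylbut-2-en-1-yl)-5-oxo-7-(triethylsilyloxy)oct-3-ynoate | CC[Si](CC)(CC)O[C@H](C)[C@@H](C)C(=O)C#C[C@](C[C@H]1C[C@@H](C(C)=C)C1(C)C)(CC=C(C)C)C(=O)OC
F2 | step 16 | (E)-enaminone, pyrrolidine adduct of F1 with nitrogen on C6 | CC[Si](CC)(CC)O[C@H](C)[C@@H](C)C(=O)/C=C(/N1CCCC1)[C@](C[C@H]2C[C@@H](C(C)=C)C2(C)C)(CC=C(C)C)C(=O)OC
F3 | step 16 | methyl (3S)-3-(2-chloro-2-oxoethyl)octanoate | ClC(=O)C[C@@H](CCCCC)CC(=O)OC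
F4 | step 16 | diacyl enamine, F2 acylated at C5 with F3 | CC[Si](CC)(CC)O[C@H](C)[C@@H](C)C(=O)C(C(=O)C[C@@H](CCCCC)CC(=O)OC)=C(N1CCCC1)[C@](C[C@H]2C[C@@H](C(C)=C)C2(C)C)(CC=C(C)C)C(=O)OC
F5 | step 5 | methyl 2-{[(1R,3S)-2,2-dimethyl-3-(prop-1-en-2-yl)cyclobutyl]methyl}-3-oxobutanoate (both α-epimers) | CC(=O)C(C[C@H]1C[C@@H](C(C)=C)C1(C)C)C(=O)OC
F6 | step 5 | methyl (3S)-2-{[(1R,3S)-2,2-dimethyl-3-(prop-1-en-2-yl)cyclobutyl]methyl}-3-hydroxybutanoate (both α-epimers) | O[C@@H](C)C(C[C@H]1C[C@@H](C(C)=C)C1(C)C)C(=O)OC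
F7 | step 6 | Z-enamine of F5 with L-valine tert-butyl ester | C/C(N[C@@H](C(C)C)C(=O)OC(C)(C)C)=C(/C(=O)OC)C[C@H]1C[C@@H](C(C)=C)C1(C)C
F8 | step 6 | prenylated imine, (R) at the quaternary carbon | CC(=N[C@@H](C(C)C)C(=O)OC(C)(C)C)[C@](C[C@H]1C[C@@H](C(C)=C)C1(C)C)(CC=C(C)C)C(=O)OC
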